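Start with the easy step: time one turn of the catalyst.

    coupling partner + free catalyst → catalyst intermediate A (k1 = 66 M⁻¹ h⁻¹)
    substrate + catalyst intermediate A → catalyst intermediate B (k2 = 270 M⁻¹ h⁻¹)
    catalyst intermediate B ⇌ released group + catalyst intermediate C (K3 = 0.060 M, k3 = 11 h⁻¹)
    catalyst intermediate C → free catalyst + target (k4 = 12 h⁻¹)
    coupling partner + released group ⇌ idle adduct, settled at all times (K5 = 590 M⁻¹)

common to all: free catalyst 0.5 mol%
- beta: substrate 0.050 M; coupling partner 3.00 equiv (fed, over 40.0 h); time 50 h; a stirred flask in which coupling partner is dosed at a steady rate over 40.0 h without added volume, worked up at 50 h
- zeta: substrate 0.050 M (fed, over 40.0 h); coupling partner 3.00 equiv; time 50 h; all but substrate at the start; substrate goes in evenly over 40.0 h, the run ends at 50 h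
- delta: substrate 0.050 M; coupling partner 3.00 equiv; one stirred flow tank at steady state, fed with the mixture as stated, mean residence time 50 h
- gamma: substrate 0.050 M; coupling partner 3.00 equiv; time 50 h; everything together in a closed stirred flask, run for 50 h

1. the set-up with the highest amount of target at the outlet or at the end, in percent of the substrate put in ("none" if the first two lie within 2 percentage points) (beta / zeta / delta / gamma / none)
2. amount of target at the outlet or at the end, in percent of the substrate put in, beta
3. amount of target at the outlet or at the end, in percent of the substrate put in, zeta
4. amount of target at the outlet or at the end, in percent of the substrate put in, delta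
5. amount of target at the outlet or at the end, in percent of the substrate put in, gamma

- for released group the idle adduct is counted in
- the stated concentrations are those of everything mixed, before any reaction; amounts are the same in each set-up
- the feed brings no volume worth counting
- run time (beta): 50 h

Take gamma, the closed flask. One turn of the catalyst is a row of waits. Free catalyst waits for coupling partner, and the wait is the inverse of the rate constant times the partner concentration. Catalyst intermediate A waits for substrate in the same way. Catalyst intermediates B and C wait the inverse of their own constants, together 0.174 h. I drop the undoing of step 3. The sum is the cycle time, also called the turnover time. Each turn makes 0.5 mol% of target on the substrate charged, so the yield is that loading times the run time, divided by the cycle time.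

At the charge:

cycle time = 0.101 h + 0.0741 h + 0.174 h = 0.349 h

yield = 71.6%

But the concentrations fall, so the waits grow. Each target costs one substrate and two partners, one in step 1 and one as idle adduct. The second goes because K5 times the partner concentration stays at 70.8 at mid-run. So take the middle, with substrate at 0.7 of its charge, 0.0350 M, and partner at 0.120 M:

cycle time = 0.406 h

yield = 61.5%

The weak link is one midpoint standing for a whole curve. So I reforge it. That yield puts the end at substrate 0.0192 M and partner 0.0885 M:

end cycle time = 0.538 h

Weigh start, middle and end as 1 : 4 : 1:

average = 0.419 h

yield = 59.7%

That average is the mean cycle time, the time of one turn averaged over the run. I commit to this yield for gamma.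

The forecast named gamma as best, with 48% for beta, 48% for zeta, 52% for delta and 60% for gamma, holding that “the run is limited by turnover”.

The simulation gives gamma 59.9%, the highest, with beta at 46.4% and zeta at 47.5%. The undoing of step 3, dropped above, makes no difference in gamma. Now take delta, the tank. It holds one concentration everywhere, so its mean cycle time is a single cycle time. With substrate at 0.0241 M and partner at 0.0986 M, that is 0.482 h, longer than the 0.419 h of gamma. The same division over the residence time gives 51.9%, and delta stands at 51.6%.

(Its constants were drawn at random within sensible limits.)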